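**Plan**

- Retrosynthesis: the two pivalate esters come off last. Ring B is then cut at C1'–C6' and C2'–C3' (with the C6'–O bridge bond), giving furan and a ring A aryl ynone.
- Feature used: ring B carries acyl at C1', prenyl at C2' and OH at C3', followed by three unsubstituted CH (C4'–C6'). C1' and C2' are the two alkyne carbons; C3'–C6' and the oxygen are furan.
- The ynone is cut at the C(=O)–C(sp) bond into a ring A acid chloride and 5-methylhex-4-en-1-yne. The ring A prenyl is cut at the aryl–CH2 bond, and the enyne at its propargylic C–C bond.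
- Forward: bought ring A is esterified, prenylated and oxidized to the acid; the enyne is made in two steps; acyl–alkynyl coupling gives the ynone; ring B is built on it in step 7; ester cleavage ends the route.
- Stereochemistry: the target has no stereocentre and no E/Z-isomeric alkene. The two bridgehead centres of the cycloadduct are racemic and vanish on aromatization.

Key step: step 7

Assumption: tributyl(3-methylbut-2-en-1-yl)stannane is taken as a purchasable reagent, and "prenyl" means 3-methylbut-2-en-1-yl throughout.

**Route**

Step 1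
Reactants: 1 5-bromo-2,4-dihydroxybenzaldehyde
Product: 2 5-bromo-2,4-bis(pivaloyloxy)benzaldehyde
Conditions: PivCl (2.5 equiv), Et3N (3 equiv), DMAP (10 mol %), CH2Cl2, 0 °C → rt
Reagents that add atoms: pivaloyl chloride, CC(C)(C)C(=O)Cl
Why: DMAP-catalysed O-acylation esterifies both phenols (the hydrogen-bonded 2-OH included), and the hindered aryl esters keep the ortho oxygen from cyclizing onto the later ynone, make ring A electron-poor and tolerate Lewis acid.

Step 2
Reactants: 2 5-bromo-2,4-bis(pivaloyloxy)benzaldehyde; 3 tributyl(3-methylbut-2-en-1-yl)stannane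
Product: 4 2,4-bis(pivaloyloxy)-5-(3-methylbut-2-en-1-yl)benzaldehyde
Conditions: Pd(PPh3)4 (5 mol %), DMF, 90 °C
Reagents that add atoms: none
Why: Stille coupling, in which zerovalent palladium inserts into the electron-poor aryl C–Br bond and the allyl group is transferred through its less hindered CH2 terminus, should give the linear prenyl arene under base-free conditions that leave aldehyde and esters alone.

Step 3
Reactants: 4 2,4-bis(pivaloyloxy)-5-(3-methylbut-2-en-1-yl)benzaldehyde
Product: 5 2,4-bis(pivaloyloxy)-5-(3-methylbut-2-en-1-yl)benzoic acid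
Conditions: NaClO2, NaH2PO4, 2-methyl-2-butene (30 equiv), t-BuOH/H2O, 0 °C → rt
Reagents that add atoms: sodium chlorite, [Na+].[O-]Cl=O
Why: Pinnick oxidation converts the aldehyde into the acid at about pH 4, where aryl pivalates are stable, and the large excess of 2-methyl-2-butene traps hypochlorous acid before it can reach the prenyl olefin.

Step 4
Reactants: 6 trimethylsilylacetylene; 7 prenyl bromide (1-bromo-3-methylbut-2-ene)
Product: 9 trimethyl(5-methylhex-4-en-1-yn-1-yl)silane, via (trimethylsilylethynyl)magnesium bromide 8 (not isolated)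
Conditions: EtMgBr, THF, 0 → 40 °C; then CuBr·SMe2 (5 mol %), 7, THF, 0 °C → rt
Reagents that add atoms: none
Why: Copper-catalysed allylic substitution of the alkynyl Grignard reagent on prenyl bromide should take place at the unhindered primary carbon (SN2 mode) and give the skipped enyne, with the silyl group blocking double alkylation.

Step 5
Reactants: 9 trimethyl(5-methylhex-4-en-1-yn-1-yl)silane
Product: 10 5-methylhex-4-en-1-yne
Conditions: K2CO3 (20 mol %), MeOH, 0 °C → rt; pentane extraction, careful distillation (volatile)
Reagents that add atoms: none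
Why: Methoxide-mediated protodesilylation of the alkynylsilane is fast under these mild conditions, which are too weakly basic to isomerize the skipped enyne.

Step 6
Reactants: 5 2,4-bis(pivaloyloxy)-5-(3-methylbut-2-en-1-yl)benzoic acid; 10 5-methylhex-4-en-1-yne
Product: 12 1-[2,4-bis(pivaloyloxy)-5-(3-methylbut-2-en-1-yl)phenyl]-6-methylhept-5-en-2-yn-1-one, via 2,4-bis(pivaloyloxy)-5-(3-methylbut-2-en-1-yl)benzoyl chloride 11 (not isolated)
Conditions: 1-chloro-N,N,2-trimethylprop-1-en-1-amine (1.05 equiv), CH2Cl2, 0 °C → rt; then 10 (1.3 equiv), PdCl2(PPh3)2 (2 mol %), CuI (4 mol %), Et3N (1.1 equiv), THF, rt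
Reagents that add atoms: none
Why: The chloroenamine forms the acid chloride without free HCl that could add to the prenyl olefin, and the Pd/Cu-catalysed acyl Sonogashira coupling then joins it to the terminal alkyne with only one equivalent of amine and no alkoxide that could take up the ortho pivaloyl group.

Step 7
Reactants: 12 1-[2,4-bis(pivaloyloxy)-5-(3-methylbut-2-en-1-yl)phenyl]-6-methylhept-5-en-2-yn-1-one; 13 furan
Product: 15 cudraphenone B 2,4-dipivalate, via 7-oxanorbornadiene cycloadduct 14 (not isolated)
Conditions: 13 (30 equiv), CH2Cl2, 1.3 GPa, 25 °C; evaporate; then BF3·OEt2 (0.5 equiv), CH2Cl2, −40 → 0 °C; NaHCO3 quench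
Reagents that add atoms: none
Why: Under pressure furan adds as the 4π partner across the ynone triple bond in a concerted suprafacial (4+2) cycloaddition that forms C1'–C6' and C2'–C3' and gives oxanorbornadiene 14; after removal of furan, BF3·OEt2 ionizes a bridgehead C–O bond, a 1,2-hydride shift in the cyclohexadienyl cation gives a cyclohexadienone, and enolization gives the phenol. The closest known chemistry is the pressure-assisted Diels–Alder reaction of furan with acyl alkynes and the acid-catalysed isomerization of 7-oxanorbornadienes to phenols. Ring B closes by intermolecular cycloaddition with both bonds formed at once, and because furan is symmetrical the cycloaddition itself poses no regiochemical question. The two bridgehead stereocentres of 14 form as a racemate fixed by the bicyclic frame and are erased on aromatization, so nothing stereochemical needs control. The selectivity needed is in the bridge opening: cleavage of the C6'–O bond puts the positive charge on C6', C2' (prenyl-bearing) and C4', whereas cleavage of C3'–O would put it on the acylated C1', so the oxygen should stay on C3' beside the prenyl group. Pressure in place of a Lewis acid during the cycloaddition avoids Friedel–Crafts conjugate addition of furan, the electron-poor ester-bearing aryl ketone keeps the alkyl-substituted ynone as reactive as possible, and a substoichiometric amount of BF3·OEt2 at low temperature (a reagent in which phenols are routinely C-prenylated) should spare both prenyl groups.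

Step 8
Reactants: 15 cudraphenone B 2,4-dipivalate
Product: 16 cudraphenone B
Conditions: K2CO3 (4 equiv), MeOH (degassed), rt, argon; aq. NH4Cl
Reagents that add atoms: none
Why: Base-mediated transesterification with methanol cleaves both aryl pivalates (each activated by the ortho or para ketone) without touching the prenyl groups or the diaryl ketone.

**Compound list**

1 | 5-bromo-2,4-dihydroxybenzaldehyde | O=Cc1cc(Br)c(O)cc1O | starting material
2 | 5-bromo-2,4-bis(pivaloyloxy)benzaldehyde | O=Cc1cc(Br)c(OC(=O)C(C)(C)C)cc1OC(=O)C(C)(C)C | intermediate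
3 | tributyl(3-methylbut-2-en-1-yl)stannane | CC(C)=CC[Sn](CCCC)(CCCC)CCCC | starting material
4 | 2,4-bis(pivaloyloxy)-5-(3-methylbut-2-en-1-yl)benzaldehyde | CC(C)=CCc1cc(C=O)c(OC(=O)C(C)(C)C)cc1OC(=O)C(C)(C)C | intermediate
5 | 2,4-bis(pivaloyloxy)-5-(3-methylbut-2-en-1-yl)benzoic acid | CC(C)=CCc1cc(C(=O)O)c(OC(=O)C(C)(C)C)cc1OC(=O)C(C)(C)C | intermediate
6 | trimethylsilylacetylene | C#C[Si](C)(C)C | starting material
7 | prenyl bromide (1-bromo-3-methylbut-2-ene) | CC(C)=CCBr | starting material
8 | (trimethylsilylethynyl)magnesium bromide | C[Si](C)(C)C#C[Mg]Br | intermediate (not isolated)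
9 | trimethyl(5-methylhex-4-en-1-yn-1-yl)silane | CC(C)=CCC#C[Si](C)(C)C | intermediate
10 | 5-methylhex-4-en-1-yne | CC(C)=CCC#C | intermediate
11 | 2,4-bis(pivaloyloxy)-5-(3-methylbut-2-en-1-yl)benzoyl chloride | CC(C)=CCc1cc(C(=O)Cl)c(OC(=O)C(C)(C)C)cc1OC(=O)C(C)(C)C | intermediate (not isolated)
12 | 1-[2,4-bis(pivaloyloxy)-5-(3-methylbut-2-en-1-yl)phenyl]-6-methylhept-5-en-2-yn-1-one | CC(C)=CCC#CC(=O)c1cc(CC=C(C)C)c(OC(=O)C(C)(C)C)cc1OC(=O)C(C)(C)C | intermediate
13 | furan | c1ccoc1 | starting material
14 | [2,4-bis(pivaloyloxy)-5-prenylphenyl][3-prenyl-7-oxabicyclo[2.2.1]hepta-2,5-dien-2-yl]methanone (racemic, one enantiomer drawn) | O=C(c1cc(CC=C(C)C)c(OC(=O)C(C)(C)C)cc1OC(=O)C(C)(C)C)C1=C(CC=C(C)C)[C@@H]2C=C[C@H]1O2 | intermediate (not isolated)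
15 | cudraphenone B 2,4-dipivalate, [2,4-bis(pivaloyloxy)-5-prenylphenyl](3-hydroxy-2-prenylphenyl)methanone | CC(C)=CCc1cc(C(=O)c2cccc(O)c2CC=C(C)C)c(OC(=O)C(C)(C)C)cc1OC(=O)C(C)(C)C | intermediate
16 | cudraphenone B, (2,4-dihydroxy-5-prenylphenyl)(3-hydroxy-2-prenylphenyl)methanone | CC(C)=CCc1cc(C(=O)c2cccc(O)c2CC=C(C)C)c(O)cc1O | target

**Count and risks**

Total steps: 8. Longest linear sequence: 6 steps (1, 2, 3, 6, 7, 8) from compound 1; the enyne branch (steps 4 and 5) joins at step 6.

Steps most likely to fail:

Step 7. The cycloaddition of the alkyl-substituted ynone may be too slow even under pressure, and acid-induced cyclization of a prenyl chain onto the new phenol or onto the cationic intermediate may compete during bridge opening. Fallback: the ring B prenyl is replaced by bromine, which activates the alkyne and is exchanged for prenyl after the acid step. Acid 5 is converted into chloride 11 as in step 6 and coupled with trimethylsilylacetylene 6 (PdCl2(PPh3)2, CuI, Et3N, THF) to give the trimethylsilyl ynone F1. Bromodesilylation (NBS, AgNO3 cat., acetone, 0 °C, dark) gives the bromo ynone F2. Heating F2 in furan 13 (60 °C, sealed tube) should give the bromo oxanorbornadiene F3, as 3-bromopropiolate-type dienophiles add to furan thermally. F3 is opened without isolation by BF3·OEt2 in CH2Cl2 to the bromophenol F4; the same charge argument places the hydroxyl beside the bromine. Stille coupling of F4 with stannane 3 (Pd(PPh3)4, DMF, 90 °C) returns to the route at compound 15.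

Step 6. The CH2 group of the ynone is both propargylic and allylic, so amine-promoted isomerization to an allenyl or dienyl ketone may erode the product. Fallback: the ynone is formed under neutral oxidative conditions. Alkyne 10 is deprotonated (n-BuLi, THF, −78 °C) to the lithium acetylide F5, which is added to aldehyde 4 at −78 °C. The alkoxide is quenched at that temperature with acetic acid, before the ortho pivaloyl group can migrate, to give the racemic propargylic alcohol F6. Oxidation with Dess–Martin periodinane (NaHCO3, CH2Cl2, 0 °C) returns to the route at compound 12.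

Step 2. The allyl transfer may lose regiocontrol, with coupling through the tertiary carbon giving the 1,1-dimethylallyl isomer, and protodestannylation may compete. Fallback: the regiochemical question is removed by a two-carbon-shorter chain. Bromide 2 is coupled with allyltributylstannane (Pd(PPh3)4, toluene, 100 °C) to give the allyl aldehyde F7. Cross-metathesis of F7 with 2-methyl-2-butene as solvent (second-generation Grubbs catalyst, (H2IMes)(PCy3)Cl2Ru=CHPh, 40 °C) returns to the route at compound 4.

**Further compounds**

F1 | step 7 | 1-[2,4-bis(pivaloyloxy)-5-prenylphenyl]-3-(trimethylsilyl)prop-2-yn-1-one | C[Si](C)(C)C#CC(=O)c1cc(CC=C(C)C)c(OC(=O)C(C)(C)C)cc1OC(=O)C(C)(C)C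
F2 | step 7 | 3-bromo-1-[2,4-bis(pivaloyloxy)-5-prenylphenyl]prop-2-yn-1-one | BrC#CC(=O)c1cc(CC=C(C)C)c(OC(=O)C(C)(C)C)cc1OC(=O)C(C)(C)C
F3 | step 7 | [2,4-bis(pivaloyloxy)-5-prenylphenyl][3-bromo-7-oxabicyclo[2.2.1]hepta-2,5-dien-2-yl]methanone (racemic, one enantiomer drawn) | O=C(c1cc(CC=C(C)C)c(OC(=O)C(C)(C)C)cc1OC(=O)C(C)(C)C)C1=C(Br)[C@@H]2C=C[C@H]1O2
F4 | step 7 | (2-bromo-3-hydroxyphenyl)[2,4-bis(pivaloyloxy)-5-prenylphenyl]methanone | O=C(c1cccc(O)c1Br)c1cc(CC=C(C)C)c(OC(=O)C(C)(C)C)cc1OC(=O)C(C)(C)C
F5 | step 6 | (5-methylhex-4-en-1-yn-1-yl)lithium | [Li]C#CCC=C(C)C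
F6 | step 6 | 1-[2,4-bis(pivaloyloxy)-5-prenylphenyl]-6-methylhept-5-en-2-yn-1-ol (racemic) | CC(C)=CCC#CC(O)c1cc(CC=C(C)C)c(OC(=O)C(C)(C)C)cc1OC(=O)C(C)(C)C
F7 | step 2 | 5-allyl-2,4-bis(pivaloyloxy)benzaldehyde | C=CCc1cc(C=O)c(OC(=O)C(C)(C)C)cc1OC(=O)C(C)(C)C
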